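**Plan**
- Retrosynthesis: cut the two side-chain ArO–CH(CH3) ether bonds (carbinols back to ketones), then the two phenolic C–O bonds (back to aryl bromides), then both ring bonds O1–C2 and O1–C5 of the oxolane (back to a seven-membered cyclic sulfate of a 1,4-diol), then the two aryl–carbonyl bonds (back to (2R,3R)-dimethylsuccinic anhydride), and last the C3–C4 bond (two propionyl units).
- Forward: C3–C4 is made by joining two molecules of the propionimide through their enolates, the two different aryl ketones are attached one after the other, the diol is tied into a 1,3,2-dioxathiepane, and this ring contracts to the oxolane, the only ring the route builds. The bromides then become phenols, both side chains are attached there, and debenzylation ends the route.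
- Enabling feature: in the oxolane ring (O1, C2, C3, C4, C5) each aryl at C2 and C5 is cis to the methyl next to it at C3 and C4, and the methyls are trans. The ring is locally C2-symmetric about the axis through O1 and the midpoint of C3–C4, so it maps onto a C2-symmetric anti,anti-1,4-diol that one external oxygen inverts at both benzylic carbons.
- Stereochemistry: C3 and C4 come from the (S)-4-benzyloxazolidinone auxiliary; C2 and C5 from a matched oxazaborolidine reduction followed by two SN2 inversions; the aryloxy-bearing side-chain carbons from ethyl (S)-lactate with inversion; the side-chain carbinols from Felkin–Anh reduction.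

Key step: step 10

Remark on the chemistry: the two benzylic ends of cyclic sulfate 15 differ only in a remote meta-alkoxy group, so opening may begin at either end. Both regioisomeric intermediates converge on 18; one regioisomer is drawn for 16, 17 and the fallback compounds. Cyclic sulfite 14 is expected as a mixture of epimers at sulfur, both of which oxidise to 15.

**Route**

Step 1
Reactants: 1 (S)-4-benzyl-3-propanoyl-1,3-oxazolidin-2-one (2 equiv; two molecules are joined at their α-carbons)
Product: 2 (4S,4'S)-3,3'-[(2R,3R)-2,3-dimethylbutanedioyl]bis(4-benzyl-1,3-oxazolidin-2-one)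
Conditions: LiN(i-Pr)2 (1 equiv per imide), THF, −78 °C; then TiCl4 (1 equiv per imide), −78 °C to rt
Reagents that add atoms: a second molecule of (S)-4-benzyl-3-propanoyl-1,3-oxazolidin-2-one 1, CCC(=O)N1C(=O)OC[C@@H]1Cc1ccccc1
Why: Oxidative homocoupling of two chelated (Z)-enolates of 1 by tetravalent titanium (enolate dimerisation, one electron per enolate), in which each α-carbon forms the new C–C bond on the face away from the C4 benzyl group, so both methyl-bearing carbons should arise R.

Step 2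
Reactants: 2 (4S,4'S)-3,3'-[(2R,3R)-2,3-dimethylbutanedioyl]bis(4-benzyl-1,3-oxazolidin-2-one)
Product: 3 (2R,3R)-2,3-dimethylbutanedioic acid
Conditions: LiOH, H2O2, THF/H2O, 0 °C; then Na2SO3 aq; then HCl aq
Reagents that add atoms: hydrogen peroxide (as LiOOH), OO
Why: Hydroperoxide cleavage of the N-acyloxazolidinone at the exocyclic carbonyl, a nucleophile too weakly basic to epimerise the α-centres, with sulfite reducing the peracid and the auxiliary recovered.

Step 3
Reactants: 3 (2R,3R)-2,3-dimethylbutanedioic acid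
Product: 4 (3R,4R)-3,4-dimethyloxolane-2,5-dione
Conditions: CH3COCl (neat), 50 °C
Reagents that add atoms: none
Why: Cyclodehydration through the mixed anhydride under mild, base-free conditions, which should leave the trans-dimethyl centres unepimerised.

Step 4
Reactants: 4 (3R,4R)-3,4-dimethyloxolane-2,5-dione; 5 1-bromo-4-iodo-2-methoxybenzene
Product: 7 (2R,3R)-4-(4-bromo-3-methoxyphenyl)-2,3-dimethyl-4-oxobutanoic acid, via 4-bromo-3-methoxyphenylmagnesium chloride 6 (not isolated)
Conditions: 5, i-PrMgCl·LiCl, THF, −20 °C; then added to 4 (slight excess), THF, −78 °C; HCl aq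
Reagents that add atoms: none
Why: Iodine–magnesium exchange is selective for the C–I bond, and the aryl Grignard reagent opens the C2-symmetric anhydride once (acylation by a cyclic anhydride), the resulting carboxylate and the hindered ketone resisting further addition at −78 °C.

Step 5
Reactants: 7 (2R,3R)-4-(4-bromo-3-methoxyphenyl)-2,3-dimethyl-4-oxobutanoic acid
Product: 8 S-(pyridin-2-yl) (2R,3R)-4-(4-bromo-3-methoxyphenyl)-2,3-dimethyl-4-oxobutanethioate
Conditions: 2,2'-dipyridyl disulfide, PPh3, CH2Cl2, rt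
Reagents that add atoms: 2,2'-dipyridyl disulfide, c1ccc(SSc2ccccn2)nc1
Why: Redox condensation (phosphine/disulfide thioesterification) in which the acyloxyphosphonium ion is trapped by pyridine-2-thiolate under neutral conditions, so the epimerisable centres are not touched.

Step 6
Reactants: 9 2-bromo-5-iodophenol
Product: 10 2-(benzyloxy)-1-bromo-4-iodobenzene
Conditions: BnBr, K2CO3, DMF, rt
Reagents that add atoms: benzyl bromide, BrCc1ccccc1
Why: Williamson etherification of the phenoxide with a benzylic halide.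

Step 7
Reactants: 8 S-(pyridin-2-yl) (2R,3R)-4-(4-bromo-3-methoxyphenyl)-2,3-dimethyl-4-oxobutanethioate; 10 2-(benzyloxy)-1-bromo-4-iodobenzene
Product: 12 (2R,3R)-1-[3-(benzyloxy)-4-bromophenyl]-4-(4-bromo-3-methoxyphenyl)-2,3-dimethylbutane-1,4-dione, via 3-(benzyloxy)-4-bromophenylmagnesium chloride 11 (not isolated)
Conditions: 10, i-PrMgCl·LiCl, THF, −20 °C; then added to 8, THF, −78 °C; NH4Cl aq
Reagents that add atoms: none
Why: Ketone synthesis by acylation of a Grignard reagent with an S-(2-pyridyl) thioester, where chelation of magnesium between pyridine nitrogen and thioester carbonyl makes acyl substitution at −78 °C far faster than addition to the hindered α-branched aryl ketone.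

Step 8
Reactants: 12 (2R,3R)-1-[3-(benzyloxy)-4-bromophenyl]-4-(4-bromo-3-methoxyphenyl)-2,3-dimethylbutane-1,4-dione
Product: 13 (1R,2R,3R,4R)-1-[3-(benzyloxy)-4-bromophenyl]-4-(4-bromo-3-methoxyphenyl)-2,3-dimethylbutane-1,4-diol
Conditions: 1-methyl-3,3-diphenyltetrahydro-1H,3H-pyrrolo[1,2-c][1,3,2]oxazaborole (0.4 equiv; enantiomer chosen for the (R)-carbinols of 13), BH3·SMe2, THF, −20 to 0 °C; MeOH quench
Reagents that add atoms: none
Why: Corey–Bakshi–Shibata reduction in which, with the aryl ring as the large group, the chosen oxazaborolidine enantiomer should deliver hydride to give the (R)-carbinol at each ketone, the same face that Felkin–Anh control from the adjacent (R)-methyl centre favours (matched), so both carbinols end up anti to their neighbouring methyl.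

Step 9
Reactants: 13 (1R,2R,3R,4R)-1-[3-(benzyloxy)-4-bromophenyl]-4-(4-bromo-3-methoxyphenyl)-2,3-dimethylbutane-1,4-diol
Product: 15 (4R,5R,6R,7R)-4-[3-(benzyloxy)-4-bromophenyl]-7-(4-bromo-3-methoxyphenyl)-5,6-dimethyl-1,3,2-dioxathiepane 2,2-dioxide, via cyclic sulfite 14 (not isolated)
Conditions: SOCl2, Et3N, CH2Cl2, −40 to 0 °C; then RuCl3·xH2O (cat.), NaIO4, MeCN/EtOAc/H2O, 0 °C, short contact time
Reagents that add atoms: thionyl chloride, O=S(Cl)Cl; sodium periodate, [Na+].[O-]I(=O)(=O)=O
Why: Two-stage cyclic sulfate synthesis (cyclic sulfite from the diol, then RuO4-catalysed oxidation at sulfur) that breaks no C–O bond, so all four stereocentres are carried over unchanged.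

Step 10
Reactants: 15 (4R,5R,6R,7R)-4-[3-(benzyloxy)-4-bromophenyl]-7-(4-bromo-3-methoxyphenyl)-5,6-dimethyl-1,3,2-dioxathiepane 2,2-dioxide
Product: 18 (2S,3R,4R,5S)-2-[3-(benzyloxy)-4-bromophenyl]-5-(4-bromo-3-methoxyphenyl)-3,4-dimethyloxolane, via acetoxy sulfate cesium salt 16 (not isolated), via hydroxy sulfate cesium salt 17 (not isolated)
Conditions: CsOAc, DMF, 0 °C to rt; then Cs2CO3, MeOH, 50 °C
Reagents that add atoms: cesium acetate, CC(=O)[O-].[Cs+]
Why: Proposed new method: acetate opens the seven-membered cyclic sulfate by SN2 attack at one benzylic carbon (inversion) to give 16, methanolysis unmasks that oxygen as the alkoxide of 17, and the alkoxide displaces the remaining sulfate monoester at the other benzylic carbon (second inversion), so O1–C2 and O1–C5 are both formed and sulfate is expelled; the closest known reactions are the double displacement that converts 1,4-diol cyclic sulfates into phospholanes, thiolanes and pyrrolidines, the carboxylate opening of cyclic sulfates, and alkoxide displacement of a sulfate monoester in epoxide formation. The oxolane closes in a 5-exo-tet mode. Both new stereocentres (C2 and C5) are controlled by stereospecific backside attack on the (R)-carbinol carbons set in step 8, which turns each aryl from trans to cis relative to its neighbouring methyl, and because the core is locally C2-symmetric either end may open first. The step needs substitution at carbon to win over attack at sulfur, ionisation and elimination: carboxylates open cyclic sulfates at carbon, acetate is a weak base, the para-bromo substituents (the meta-alkoxy groups being only inductively withdrawing) disfavour benzylic cations, and the second displacement is intramolecular.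

Step 11
Reactants: 18 (2S,3R,4R,5S)-2-[3-(benzyloxy)-4-bromophenyl]-5-(4-bromo-3-methoxyphenyl)-3,4-dimethyloxolane
Product: 20 2-(benzyloxy)-4-[(2S,3R,4R,5S)-5-(4-hydroxy-3-methoxyphenyl)-3,4-dimethyloxolan-2-yl]phenol, via bis(pinacol boronate) 19 (not isolated)
Conditions: B2pin2, [1,1'-bis(diphenylphosphino)ferrocene]PdCl2 (cat.), KOAc, 1,4-dioxane, 90 °C; then THF, NaOH aq, H2O2, 0 °C to rt
Reagents that add atoms: hydrogen peroxide, OO; bis(pinacolato)diboron (boron of 19 only), CC1(C)OB(B2OC(C)(C)C(C)(C)O2)OC1(C)C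
Why: Miyaura borylation of both aryl bromides followed by in-flask oxidation of the aryl boronates with alkaline peroxide (aryl migration from boron to oxygen), conditions under which the benzyl ether and the oxolane centres are inert.

Step 12
Reactants: 21 ethyl (S)-2-hydroxypropanoate
Product: 22 (S)-2-hydroxy-N-methoxy-N-methylpropanamide
Conditions: MeNHOMe·HCl, i-PrMgCl, THF, −20 to 0 °C
Reagents that add atoms: N,O-dimethylhydroxylamine hydrochloride, CNOC.Cl
Why: Aminolysis of the ester by the magnesium amide of N,O-dimethylhydroxylamine (Weinreb amide synthesis), the lactate centre being shielded from epimerisation as its magnesium alkoxide.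

Step 13
Reactants: 22 (S)-2-hydroxy-N-methoxy-N-methylpropanamide; 23 (3,4-dimethoxyphenyl)magnesium bromide (commercial THF solution)
Product: 24 (S)-1-(3,4-dimethoxyphenyl)-2-hydroxypropan-1-one
Conditions: i-PrMgCl (1 equiv), THF, −20 °C; then 23, 0 °C to rt; NH4Cl aq
Reagents that add atoms: none
Why: Weinreb ketone synthesis on the preformed magnesium alkoxide, the chelated tetrahedral intermediate collapsing only on work-up so that neither over-addition nor loss of the (S)-centre is expected.

Step 14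
Reactants: 24 (S)-1-(3,4-dimethoxyphenyl)-2-hydroxypropan-1-one
Product: 25 (S)-1-(3,4-dimethoxyphenyl)-1-oxopropan-2-yl 4-methylbenzenesulfonate
Conditions: TsCl, pyridine, CH2Cl2, 0 °C
Reagents that add atoms: 4-methylbenzenesulfonyl chloride, Cc1ccc(S(=O)(=O)Cl)cc1
Why: O-Sulfonylation with retention at carbon, pyridine being too weak a base to enolise the ketone.

Step 15
Reactants: 20 2-(benzyloxy)-4-[(2S,3R,4R,5S)-5-(4-hydroxy-3-methoxyphenyl)-3,4-dimethyloxolan-2-yl]phenol; 25 (S)-1-(3,4-dimethoxyphenyl)-1-oxopropan-2-yl 4-methylbenzenesulfonate (2.4 equiv)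
Product: 26 (R)-2-{2-(benzyloxy)-4-[(2S,3R,4R,5S)-5-(4-{[(R)-1-(3,4-dimethoxyphenyl)-1-oxopropan-2-yl]oxy}-3-methoxyphenyl)-3,4-dimethyloxolan-2-yl]phenoxy}-1-(3,4-dimethoxyphenyl)propan-1-one
Conditions: BEMP (2-tert-butylimino-2-diethylamino-1,3-dimethylperhydro-1,3,2-diazaphosphorine), MeCN, 0 °C to rt
Reagents that add atoms: none
Why: Twofold Williamson O-alkylation of the phenoxides by the activated α-keto tosylate with SN2 inversion, giving the (R)-aryloxy centres, while the non-nucleophilic phosphazene base and low temperature should avoid epimerisation of the α-aryloxy ketones.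

Step 16
Reactants: 26 (R)-2-{2-(benzyloxy)-4-[(2S,3R,4R,5S)-5-(4-{[(R)-1-(3,4-dimethoxyphenyl)-1-oxopropan-2-yl]oxy}-3-methoxyphenyl)-3,4-dimethyloxolan-2-yl]phenoxy}-1-(3,4-dimethoxyphenyl)propan-1-one
Product: 27 (1R,2R)-2-{2-(benzyloxy)-4-[(2S,3R,4R,5S)-5-(4-{[(1R,2R)-1-(3,4-dimethoxyphenyl)-1-hydroxypropan-2-yl]oxy}-3-methoxyphenyl)-3,4-dimethyloxolan-2-yl]phenoxy}-1-(3,4-dimethoxyphenyl)propan-1-ol
Conditions: Bu4NBH4, CH2Cl2/MeOH, −20 °C
Reagents that add atoms: none
Why: Felkin–Anh reduction under non-chelating conditions, in which the quaternary ammonium counter-ion cannot bridge the two oxygens, the C–OAr bond lies anti to the incoming hydride and attack past the α-hydrogen should give the (1R,2R)-threo alcohol at both ketones.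

Step 17
Reactants: 27 (1R,2R)-2-{2-(benzyloxy)-4-[(2S,3R,4R,5S)-5-(4-{[(1R,2R)-1-(3,4-dimethoxyphenyl)-1-hydroxypropan-2-yl]oxy}-3-methoxyphenyl)-3,4-dimethyloxolan-2-yl]phenoxy}-1-(3,4-dimethoxyphenyl)propan-1-ol
Product: 28 manassantin B1
Conditions: H2 (1 atm), Pd/C, EtOAc, rt, stopped at full conversion
Reagents that add atoms: none
Why: Hydrogenolysis of the aryl benzyl ether over palladium under neutral conditions, which is much faster than cleavage of the secondary benzylic C–O bonds of the oxolane and the side chains.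

**Compound list**

1 | (S)-4-benzyl-3-propanoyl-1,3-oxazolidin-2-one | CCC(=O)N1C(=O)OC[C@@H]1Cc1ccccc1 | starting material
2 | (4S,4'S)-3,3'-[(2R,3R)-2,3-dimethylbutanedioyl]bis(4-benzyl-1,3-oxazolidin-2-one) | O=C([C@H](C)[C@@H](C)C(=O)N1C(=O)OC[C@@H]1Cc1ccccc1)N1C(=O)OC[C@@H]1Cc1ccccc1 | intermediate
3 | (2R,3R)-2,3-dimethylbutanedioic acid | O=C(O)[C@H](C)[C@@H](C)C(=O)O | intermediate
4 | (3R,4R)-3,4-dimethyloxolane-2,5-dione | O=C1[C@H](C)[C@@H](C)C(=O)O1 | intermediate
5 | 1-bromo-4-iodo-2-methoxybenzene | COc1cc(I)ccc1Br | starting material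
6 | 4-bromo-3-methoxyphenylmagnesium chloride (LiCl complex, formed in the flask) | COc1cc([Mg]Cl)ccc1Br | intermediate
7 | (2R,3R)-4-(4-bromo-3-methoxyphenyl)-2,3-dimethyl-4-oxobutanoic acid | COc1cc(C(=O)[C@H](C)[C@@H](C)C(=O)O)ccc1Br | intermediate
8 | S-(pyridin-2-yl) (2R,3R)-4-(4-bromo-3-methoxyphenyl)-2,3-dimethyl-4-oxobutanethioate | COc1cc(C(=O)[C@H](C)[C@@H](C)C(=O)Sc2ccccn2)ccc1Br | intermediate
9 | 2-bromo-5-iodophenol | Oc1cc(I)ccc1Br | starting material
10 | 2-(benzyloxy)-1-bromo-4-iodobenzene | Brc1ccc(I)cc1OCc1ccccc1 | intermediate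
11 | 3-(benzyloxy)-4-bromophenylmagnesium chloride (LiCl complex, formed in the flask) | Cl[Mg]c1ccc(Br)c(OCc2ccccc2)c1 | intermediate
12 | (2R,3R)-1-[3-(benzyloxy)-4-bromophenyl]-4-(4-bromo-3-methoxyphenyl)-2,3-dimethylbutane-1,4-dione | COc1cc(C(=O)[C@H](C)[C@@H](C)C(=O)c2ccc(Br)c(OCc3ccccc3)c2)ccc1Br | intermediate
13 | (1R,2R,3R,4R)-1-[3-(benzyloxy)-4-bromophenyl]-4-(4-bromo-3-methoxyphenyl)-2,3-dimethylbutane-1,4-diol | Brc1ccc([C@H](O)[C@H](C)[C@@H](C)[C@@H](O)c2ccc(Br)c(OC)c2)cc1OCc1ccccc1 | intermediate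
14 | (4R,5R,6R,7R)-4-[3-(benzyloxy)-4-bromophenyl]-7-(4-bromo-3-methoxyphenyl)-5,6-dimethyl-1,3,2-dioxathiepane 2-oxide (sulfur epimers, formed in the flask) | Brc1ccc([C@@H]2OS(=O)O[C@@H](c3ccc(Br)c(OC)c3)[C@H](C)[C@H]2C)cc1OCc1ccccc1 | intermediate
15 | (4R,5R,6R,7R)-4-[3-(benzyloxy)-4-bromophenyl]-7-(4-bromo-3-methoxyphenyl)-5,6-dimethyl-1,3,2-dioxathiepane 2,2-dioxide | Brc1ccc([C@@H]2OS(=O)(=O)O[C@@H](c3ccc(Br)c(OC)c3)[C@H](C)[C@H]2C)cc1OCc1ccccc1 | intermediate
16 | cesium (1R,2R,3R,4S)-4-(acetyloxy)-4-[3-(benzyloxy)-4-bromophenyl]-1-(4-bromo-3-methoxyphenyl)-2,3-dimethylbutyl sulfate (formed in the flask) | CC(=O)O[C@H](c1ccc(Br)c(OCc2ccccc2)c1)[C@H](C)[C@@H](C)[C@@H](OS(=O)(=O)[O-])c1ccc(Br)c(OC)c1.[Cs+] | intermediate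
17 | cesium (1R,2R,3R,4S)-4-[3-(benzyloxy)-4-bromophenyl]-1-(4-bromo-3-methoxyphenyl)-4-hydroxy-2,3-dimethylbutyl sulfate (formed in the flask) | O[C@H](c1ccc(Br)c(OCc2ccccc2)c1)[C@H](C)[C@@H](C)[C@@H](OS(=O)(=O)[O-])c1ccc(Br)c(OC)c1.[Cs+] | intermediate
18 | (2S,3R,4R,5S)-2-[3-(benzyloxy)-4-bromophenyl]-5-(4-bromo-3-methoxyphenyl)-3,4-dimethyloxolane | Brc1ccc([C@H]2O[C@H](c3ccc(Br)c(OC)c3)[C@H](C)[C@H]2C)cc1OCc1ccccc1 | intermediate
19 | 2-{2-(benzyloxy)-4-[(2S,3R,4R,5S)-5-[3-methoxy-4-(4,4,5,5-tetramethyl-1,3,2-dioxaborolan-2-yl)phenyl]-3,4-dimethyloxolan-2-yl]phenyl}-4,4,5,5-tetramethyl-1,3,2-dioxaborolane (formed in the flask) | CC1(C)OB(c2ccc([C@H]3O[C@H](c4ccc(B5OC(C)(C)C(C)(C)O5)c(OC)c4)[C@H](C)[C@H]3C)cc2OCc2ccccc2)OC1(C)C | intermediate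
20 | 2-(benzyloxy)-4-[(2S,3R,4R,5S)-5-(4-hydroxy-3-methoxyphenyl)-3,4-dimethyloxolan-2-yl]phenol | Oc1ccc([C@H]2O[C@H](c3ccc(O)c(OC)c3)[C@H](C)[C@H]2C)cc1OCc1ccccc1 | intermediate
21 | ethyl (S)-2-hydroxypropanoate | C[C@H](O)C(=O)OCC | starting material
22 | (S)-2-hydroxy-N-methoxy-N-methylpropanamide | C[C@H](O)C(=O)N(C)OC | intermediate
23 | (3,4-dimethoxyphenyl)magnesium bromide | COc1ccc([Mg]Br)cc1OC | starting material
24 | (S)-1-(3,4-dimethoxyphenyl)-2-hydroxypropan-1-one | C[C@H](O)C(=O)c1ccc(OC)c(OC)c1 | intermediate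
25 | (S)-1-(3,4-dimethoxyphenyl)-1-oxopropan-2-yl 4-methylbenzenesulfonate | C[C@H](OS(=O)(=O)c1ccc(C)cc1)C(=O)c1ccc(OC)c(OC)c1 | intermediate
26 | (R)-2-{2-(benzyloxy)-4-[(2S,3R,4R,5S)-5-(4-{[(R)-1-(3,4-dimethoxyphenyl)-1-oxopropan-2-yl]oxy}-3-methoxyphenyl)-3,4-dimethyloxolan-2-yl]phenoxy}-1-(3,4-dimethoxyphenyl)propan-1-one | COc1ccc(C(=O)[C@@H](C)Oc2ccc([C@H]3O[C@H](c4ccc(O[C@H](C)C(=O)c5ccc(OC)c(OC)c5)c(OC)c4)[C@H](C)[C@H]3C)cc2OCc2ccccc2)cc1OC | intermediate
27 | (1R,2R)-2-{2-(benzyloxy)-4-[(2S,3R,4R,5S)-5-(4-{[(1R,2R)-1-(3,4-dimethoxyphenyl)-1-hydroxypropan-2-yl]oxy}-3-methoxyphenyl)-3,4-dimethyloxolan-2-yl]phenoxy}-1-(3,4-dimethoxyphenyl)propan-1-ol | COc1ccc([C@@H](O)[C@@H](C)Oc2ccc([C@H]3O[C@H](c4ccc(O[C@H](C)[C@H](O)c5ccc(OC)c(OC)c5)c(OC)c4)[C@H](C)[C@H]3C)cc2OCc2ccccc2)cc1OC | intermediate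
28 | manassantin B1: (1R,2R)-1-(3,4-dimethoxyphenyl)-2-{4-[(2S,3R,4R,5S)-5-(4-{[(1R,2R)-1-(3,4-dimethoxyphenyl)-1-hydroxypropan-2-yl]oxy}-3-methoxyphenyl)-3,4-dimethyloxolan-2-yl]-2-hydroxyphenoxy}propan-1-ol | COc1ccc([C@@H](O)[C@@H](C)Oc2ccc([C@H]3O[C@H](c4ccc(O[C@H](C)[C@H](O)c5ccc(OC)c(OC)c5)c(OC)c4)[C@H](C)[C@H]3C)cc2O)cc1OC | target

**Step count and risks**

Total step count: 17. Longest linear sequence: 13 steps (steps 1–5, 7–11 and 15–17; steps 6 and 12–14 are side branches).

Steps most likely to fail: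

1. Step 10 (proposed new method). The sulfate monoester may leave too slowly from the hindered benzylic carbon, so that elimination to a styrene or solvolysis by methanol with loss of configuration overtakes ring closure. Fallback, from 15 back to 18, with the ring-closing leaving group changed to a sulfonate and every stage a known reaction: PhCO2Cs in DMF opens 15 at a benzylic carbon with inversion (the known carboxylate opening of cyclic sulfates) to the benzoyloxy sulfate cesium salt F1. Catalytic H2SO4 with a little water in THF cleaves the sulfate monoester at the S–O bond with retention and should give hydroxy benzoate F2. MsCl/Et3N at −20 °C converts the free (R)-carbinol into mesylate F3. K2CO3 in MeOH then removes the benzoate, and the alkoxide closes the oxolane by intramolecular Williamson displacement of the mesylate with inversion, giving 18.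

2. Step 9. Mono-activation of a benzylic 1,4-diol invites premature 5-exo closure to an oxolane with only one inversion, or chloride substitution, before the seven-membered sulfite forms; ruthenium tetroxide may also over-oxidise the benzyl ether or the alkoxyarenes. Fallback, from 13 back to 18 without any cyclic sulfur ester: monosilylation (TBSCl, imidazole, one equivalent) gives mono-silyl ether F4; it does not matter which hydroxyl reacts, and diol and bis-silyl ether are recycled. A Mitsunobu reaction with benzoic acid (PPh3, diisopropyl azodicarboxylate) inverts the free carbinol to silyloxy benzoate F5. Bu4NF removes the silyl group to give hydroxy benzoate F2, which is mesylated to mesylate F3 and closed with K2CO3/MeOH to 18 as in the fallback for step 10.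

3. Step 7. Over-addition of the Grignard reagent to the ketone carbonyls, or diversion of the activated γ-keto acid derivative into cyclic pseudo-acid forms, would erode the diketone. Fallback, from 7 back to 13, with the first carbonyl stored as a lactone while the second aryl is added: MeI/KHCO3 in DMF gives methyl keto ester F6. Reduction with the oxazaborolidine of step 8 (as the enantiomer that leads to the 5R centre of F7) and BH3·SMe2, then TsOH, gives the all-trans lactone F7. Grignard reagent 11 adds once to the lactone at −78 °C to give hydroxy ketone F8, in equilibrium with its lactol. A second reduction with the appropriate enantiomer of the same oxazaborolidine and BH3·SMe2 delivers diol 13.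

**Further compounds**

F1 | step 10 | cesium (1R,2R,3R,4S)-4-(benzoyloxy)-4-[3-(benzyloxy)-4-bromophenyl]-1-(4-bromo-3-methoxyphenyl)-2,3-dimethylbutyl sulfate | O=C(O[C@H](c1ccc(Br)c(OCc2ccccc2)c1)[C@H](C)[C@@H](C)[C@@H](OS(=O)(=O)[O-])c1ccc(Br)c(OC)c1)c1ccccc1.[Cs+]
F2 | step 10 | (1S,2R,3R,4R)-1-[3-(benzyloxy)-4-bromophenyl]-4-(4-bromo-3-methoxyphenyl)-4-hydroxy-2,3-dimethylbutyl benzoate | O=C(O[C@H](c1ccc(Br)c(OCc2ccccc2)c1)[C@H](C)[C@@H](C)[C@@H](O)c1ccc(Br)c(OC)c1)c1ccccc1
F3 | step 10 | (1S,2R,3R,4R)-1-[3-(benzyloxy)-4-bromophenyl]-4-(4-bromo-3-methoxyphenyl)-2,3-dimethyl-4-[(methylsulfonyl)oxy]butyl benzoate | O=C(O[C@H](c1ccc(Br)c(OCc2ccccc2)c1)[C@H](C)[C@@H](C)[C@@H](OS(C)(=O)=O)c1ccc(Br)c(OC)c1)c1ccccc1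
F4 | step 9 | (1R,2R,3R,4R)-1-[3-(benzyloxy)-4-bromophenyl]-4-(4-bromo-3-methoxyphenyl)-4-[(tert-butyldimethylsilyl)oxy]-2,3-dimethylbutan-1-ol | Brc1ccc([C@H](O)[C@H](C)[C@@H](C)[C@@H](O[Si](C)(C)C(C)(C)C)c2ccc(Br)c(OC)c2)cc1OCc1ccccc1
F5 | step 9 | (1S,2R,3R,4R)-1-[3-(benzyloxy)-4-bromophenyl]-4-(4-bromo-3-methoxyphenyl)-4-[(tert-butyldimethylsilyl)oxy]-2,3-dimethylbutyl benzoate | O=C(O[C@H](c1ccc(Br)c(OCc2ccccc2)c1)[C@H](C)[C@@H](C)[C@@H](O[Si](C)(C)C(C)(C)C)c1ccc(Br)c(OC)c1)c1ccccc1
F6 | step 7 | methyl (2R,3R)-4-(4-bromo-3-methoxyphenyl)-2,3-dimethyl-4-oxobutanoate | COc1cc(C(=O)[C@H](C)[C@@H](C)C(=O)OC)ccc1Br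
F7 | step 7 | (3R,4R,5R)-5-(4-bromo-3-methoxyphenyl)-3,4-dimethyloxolan-2-one | O=C1O[C@@H](c2ccc(Br)c(OC)c2)[C@H](C)[C@H]1C
F8 | step 7 | (2R,3R,4R)-1-[3-(benzyloxy)-4-bromophenyl]-4-(4-bromo-3-methoxyphenyl)-4-hydroxy-2,3-dimethylbutan-1-one | Brc1ccc(C(=O)[C@H](C)[C@@H](C)[C@@H](O)c2ccc(Br)c(OC)c2)cc1OCc1ccccc1
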